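**One-step world.** In a one-step world each substrate simply runs down to its own product, the faster one thins first, and the ratio of products falls as conversion climbs. I leave this note for whoever takes over the bench from me, with winter and midnight to run.

the same everywhere: free catalyst 9.2 µM
- Wednesday's: left-handed substrate 0.0067 M; right-handed substrate 0.0067 M; reagent 0.030 M (fed, over 20 min); impurity 8.2 µM; run made earlier
- Sunday's: left-handed substrate 0.010 M; right-handed substrate 0.010 M; reagent 0.060 M (fed, over 20 min); impurity 8.2 µM; run made earlier
- winter: left-handed substrate 0.010 M; right-handed substrate 0.010 M; reagent 0.0300 M (fed, over 20 min); impurity 8.2 µM; time 1.0 h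
- midnight: left-handed substrate 0.010 M; right-handed substrate 0.010 M; reagent 0.0300 M; impurity 30 µM; everything together at the start; time 1.0 h

| run | time / min | left-handed product / % | right-handed product / % |
|---|---|---|---|
| Wednesday's | 1.00 | 0 | 0 |
| Wednesday's | 2.00 | 2 | 2 |
| Wednesday's | 5.00 | 8 | 2 |
| Wednesday's | 12.0 | 16 | 8 |
| Sunday's | 3.00 | 6 | 3 |
| Sunday's | 6.00 | 12 | 6 |
| Sunday's | 10.0 | 23 | 7 |
| Sunday's | 12.0 | 28 | 12 |

(readings scatter by 1.5 percentage points)

- free catalyst is single-handed; left-handed substrate and right-handed substrate are mirror images of each other, charged as a racemate, each of them at the stated concentration
- the earlier runs were read with a standard deviation of 1.5 percentage points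
- an excess is the difference of the two amounts in percent of their sum
- an excess is below zero if the other one leads
- no earlier run changes the charge of impurity; that part of a forecast is a guess

* the winner by excess of left-handed product over right-handed product; "neither" if no more than 2 percentage points parts them (winter / midnight / neither)
* excess of left-handed product over right-handed product at the end, winter
* excess of left-handed product over right-handed product at the end, midnight

**The split.** Both routes share reagent and free catalyst, so I cancel these, and the ratio of the two rates then goes with [left-handed substrate]/[right-handed substrate]. Sunday's product ratio reads 2.00 in its first two readings and 2.68 in its last two, so these scattered readings show no fall, and I take the two substrates as staying equal. My split ratio (selectivity factor), left-handed readings summed over both runs divided by right-handed ones, reads 2.38.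

**On arrival.** You will find products in that ratio, which means an excess of 40.7 % in winter and in midnight, so I call it neither. Midnight's impurity, 30 µM against 9.2 µM of free catalyst, may stop that flask short, which is my guess; in my reckoning that changes the amount, not the split. Leave the clock alone, since in my reckoning the split does not move with conversion.

**The forecast.** The forecast says winter, with 15 % for winter and 5 % for midnight, holding that the impurity “probably suppresses the selective route”.

**The result.** The flasks give neither: winter 44.4 %, midnight 43.7 %.

    reagent + free catalyst + left-handed substrate → free catalyst + left-handed product (k = 60000 L² mol⁻² s⁻¹)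
    reagent + free catalyst + right-handed substrate → free catalyst + right-handed product (k = 23000 L² mol⁻² s⁻¹)
    left-handed substrate ⇌ right-handed substrate (k = 3.30 min⁻¹)
    free catalyst + impurity → spent catalyst (k = 2.10 × 10⁵ L mol⁻¹ min⁻¹)
    2 free catalyst ⇌ resting dimer (K = 54000 L mol⁻¹, k = 23000 L mol⁻¹ min⁻¹)

**What ran.** In winter, free catalyst stood at 10.1 % of its charge by 0.333 h, with 88.8 % as spent catalyst, 1.05 % as resting dimer and impurity at 0.328 % of its own charge, and it went on making both products while the substrates stayed level, 6.73 % and 6.76 % at 1.00 h, a product ratio of 2.60 beside my 2.38. In midnight, free catalyst stood at 0 % by 0.500 h, conversion ended at 11.7 %, and the product ratio was 2.55. Midnight's neighbour with 3.7 × 10⁻⁵ M of free catalyst reaches 71.2 % of left-handed product and 28.8 % of right-handed product, where 2.38 reckons 40.7 % and that neighbour gives 42.4 %.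

(The runs were computed for substances that don't exist; scatter was added.)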